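## Retrosynthetic overview

1. The target, (3S,4S,3'S,5'R)-3,4,3',8'-tetrahydroxy-7,8-didehydro-β,κ-caroten-6'-one, is cut at the bond between the outer alkyne carbon C8 and the methyl-bearing olefinic carbon C9, and at C9–CH3. Three components (ring-A alkyne, a 1,1-dibromopolyene and a methyl donor) are joined at C9 in one flask by trans-selective Negishi alkynylation followed by Negishi methylation.
2. Enabling feature: C9 is the fully substituted sp2 end of the C9=C10 bond and carries the alkyne carbon C8 and the methyl C19 geminally, opposite H on C10. This is the retron of a C9Br2=C10H gem-dibromoalkene whose C–Br bond trans to the polyene chain reacts first, so the order of the two couplings fixes the 9E geometry.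
3. Right half: the C9'=C10' bond comes from a boron-templated (Pabon) aldol condensation of the κ-ring 1,3-diketone 15 with dibromo-hexaenal 19, which is made from the symmetric C14 dialdehyde (commercial C10 dialdehyde 16 plus two C2 units).
4. Rings: ring A (cyclohexene) is taken intact from safranal and receives the trans-3,4-diol by Jacobsen epoxidation and SN2 hydrolysis. The κ ring (cyclopentane) is then made by semipinacol ring contraction of a Sharpless-derived cyclohexane epoxide from (4R,6R)-actinol. The key step closes no ring.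
5. Global desilylation ends the route.

Key step: step 16

Remark: carotenoid locants are used (C1–C20, primed for the κ half), and the 1,3-diketone is written as the chelated C8'-enol/C6'-ketone of the target string, the two enol forms being one rapidly equilibrating compound.

## Route

Step 1
Reactants: 1 safranal (2,6,6-trimethylcyclohexa-1,3-diene-1-carbaldehyde)
Product: 2 1-ethynyl-2,6,6-trimethylcyclohexa-1,3-diene
Conditions: Me3SiCHN2, n-BuLi, THF, −78 °C; then 1, −78 °C → rt
Reagents that add atoms: trimethylsilyldiazomethane, C[Si](C)(C)C=[N+]=[N-]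
Why: Colvin rearrangement: the lithiated diazomethane adds to the hindered dienal, loss of silanolate and N2 gives an alkylidene carbene, and its 1,2-hydrogen shift should deliver the terminal alkyne without touching the diene.

Step 2
Reactants: 2 1-ethynyl-2,6,6-trimethylcyclohexa-1,3-diene
Product: 3 (1R,6S)-3-ethynyl-2,4,4-trimethyl-7-oxabicyclo[4.1.0]hept-2-ene (the 3,4-epoxide, 3S,4R in carotenoid locants)
Conditions: (R,R)-(salen)MnCl [salen = N,N'-bis(3,5-di-tert-butylsalicylidene)-1,2-cyclohexanediamine dianion] (5 mol %), NMO, mCPBA, CH2Cl2, −78 °C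
Reagents that add atoms: mCPBA, OOC(=O)c1cccc(Cl)c1
Why: Jacobsen–Katsuki epoxidation: the cis-disubstituted C3=C4 alkene conjugated to the enyne is the privileged substrate class and the tetrasubstituted, alkyne-conjugated C5=C6 bond should stay inert, while the (R,R)-catalyst is expected to deliver oxygen to the face giving the (3S,4R)-epoxide by analogy with 1,2-dihydronaphthalene and indene.

Step 3
Reactants: 3 (1R,6S)-3-ethynyl-2,4,4-trimethyl-7-oxabicyclo[4.1.0]hept-2-ene
Product: 4 (1S,2S)-4-ethynyl-3,5,5-trimethylcyclohex-3-ene-1,2-diol (trans-diol, 3S,4S in carotenoid locants)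
Conditions: KOH, DMSO–H2O (4:1), 70 °C
Reagents that add atoms: water, O
Why: SN2 hydrolysis of a vinyl epoxide: hydroxide should attack the allylic C4 with inversion, because attack at C3 is electronically unassisted and meets a syn-axial methyl of the gem-dimethyl group, so C3 keeps its S configuration and C4 becomes S (trans-diol).

Step 4
Reactants: 4 (1S,2S)-4-ethynyl-3,5,5-trimethylcyclohex-3-ene-1,2-diol
Product: 5 (1S,2S)-1,2-bis[(tert-butyldimethylsilyl)oxy]-4-ethynyl-3,5,5-trimethylcyclohex-3-ene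
Conditions: TBSOTf (2.5 equiv), 2,6-lutidine, CH2Cl2, −20 → 0 °C
Reagents that add atoms: tert-butyldimethylsilyl trifluoromethanesulfonate, CC(C)(C)[Si](C)(C)OS(=O)(=O)C(F)(F)F
Why: Silylation of both secondary hydroxyls with the silyl triflate removes the acidic protons before the organozinc chemistry and leaves the alkyne C–H untouched.

Step 5
Reactants: 6 (4R,6R)-4-hydroxy-2,2,6-trimethylcyclohexan-1-one (actinol)
Product: 7 (4R,6R)-4-[(tert-butyldimethylsilyl)oxy]-2,2,6-trimethylcyclohexan-1-one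
Conditions: TBSCl, imidazole, DMF, rt
Reagents that add atoms: tert-butyldimethylsilyl chloride, CC(C)(C)[Si](C)(C)Cl
Why: Standard silyl protection of the secondary alcohol whose configuration becomes C3' of the target.

Step 6
Reactants: 7 (4R,6R)-4-[(tert-butyldimethylsilyl)oxy]-2,2,6-trimethylcyclohexan-1-one
Product: 9 (4R)-4-[(tert-butyldimethylsilyl)oxy]-2,6,6-trimethylcyclohex-1-en-1-yl trifluoromethanesulfonate, via lithium enolate of the ketone 8 (not isolated)
Conditions: LDA, THF, −78 °C; then PhNTf2, −78 → 0 °C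
Reagents that add atoms: N-phenylbis(trifluoromethanesulfonimide), O=S(=O)(N(c1ccccc1)S(=O)(=O)C(F)(F)F)C(F)(F)F
Why: Enolization is possible only toward the methyl-bearing α-carbon (the other α-carbon is quaternary) and O-sulfonylation of the enolate gives the tetrasubstituted enol triflate, erasing the C6 stereocentre and leaving the silyloxy centre untouched.

Step 7
Reactants: 9 (4R)-4-[(tert-butyldimethylsilyl)oxy]-2,6,6-trimethylcyclohex-1-en-1-yl trifluoromethanesulfonate
Product: 10 [(4R)-4-[(tert-butyldimethylsilyl)oxy]-2,6,6-trimethylcyclohex-1-en-1-yl]methanol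
Conditions: Bu3SnCH2OH, Pd(PPh3)4 (5 mol %), LiCl (3 equiv), 1,4-dioxane, 100 °C
Reagents that add atoms: (tributylstannyl)methanol, CCCC[Sn](CO)(CCCC)CCCC
Why: Migita–Kosugi–Stille coupling of the enol triflate with the hydroxymethylstannane (LiCl-assisted) installs the allylic CH2OH that allows reagent-controlled epoxidation and later becomes C7'.

Step 8
Reactants: 10 [(4R)-4-[(tert-butyldimethylsilyl)oxy]-2,6,6-trimethylcyclohex-1-en-1-yl]methanol
Product: 11 [(1R,4S,6R)-4-[(tert-butyldimethylsilyl)oxy]-2,2,6-trimethyl-7-oxabicyclo[4.1.0]heptan-1-yl]methanol (epoxide oxygen trans to the silyloxy group)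
Conditions: Ti(Oi-Pr)4 (10 mol %), D-(−)-diethyl tartrate (12 mol %), t-BuOOH, 4 Å MS, CH2Cl2, −20 °C
Reagents that add atoms: tert-butyl hydroperoxide, CC(C)(C)OO
Why: Sharpless asymmetric epoxidation: with D-(−)-tartrate the oxygen should be delivered to the face of the allylic alcohol opposite the C4 silyloxy group (reagent control), setting both quaternary epoxide centres (1R,6R).

Step 9
Reactants: 11 [(1R,4S,6R)-4-[(tert-butyldimethylsilyl)oxy]-2,2,6-trimethyl-7-oxabicyclo[4.1.0]heptan-1-yl]methanol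
Product: 12 [(1R,4S,6R)-4-[(tert-butyldimethylsilyl)oxy]-2,2,6-trimethyl-7-oxabicyclo[4.1.0]heptan-1-yl]methyl 4-methylbenzenesulfonate
Conditions: TsCl, Et3N, DMAP (cat.), CH2Cl2, 0 °C → rt
Reagents that add atoms: 4-methylbenzenesulfonyl chloride, Cc1ccc(cc1)S(=O)(=O)Cl
Why: Sulfonylation turns the hydroxyl into a non-participating, electron-withdrawing group that steers the next ionization and is reductively removable afterwards.

Step 10
Reactants: 12 [(1R,4S,6R)-4-[(tert-butyldimethylsilyl)oxy]-2,2,6-trimethyl-7-oxabicyclo[4.1.0]heptan-1-yl]methyl 4-methylbenzenesulfonate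
Product: 13 2-[(1R,4S)-4-[(tert-butyldimethylsilyl)oxy]-1,2,2-trimethylcyclopentyl]-2-oxoethyl 4-methylbenzenesulfonate
Conditions: BF3·OEt2 (30 mol %), CH2Cl2, −78 → −30 °C
Reagents that add atoms: none
Why: Semipinacol (Meinwald-type) ring contraction: the Lewis acid should open the epoxide at the methyl-bearing carbon (a cation next to CH2OTs is disfavoured), the CMe2 ring carbon migrates anti to the leaving oxygen and the former carbinol carbon becomes the ketone, so the quaternary ring carbon is set with inversion as R (acyl trans to the silyloxy group).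

Step 11
Reactants: 13 2-[(1R,4S)-4-[(tert-butyldimethylsilyl)oxy]-1,2,2-trimethylcyclopentyl]-2-oxoethyl 4-methylbenzenesulfonate
Product: 14 1-[(1R,4S)-4-[(tert-butyldimethylsilyl)oxy]-1,2,2-trimethylcyclopentyl]ethan-1-one
Conditions: SmI2 (2.2 equiv), THF–MeOH, −78 °C
Reagents that add atoms: none
Why: SmI2 reductive cleavage of an α-sulfonyloxy ketone (ketyl formation, loss of tosylate, protonation of the samarium enolate) should leave the methyl ketone, with no stereocentre at risk because the other α-carbon is quaternary.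

Step 12
Reactants: 14 1-[(1R,4S)-4-[(tert-butyldimethylsilyl)oxy]-1,2,2-trimethylcyclopentyl]ethan-1-one
Product: 15 1-[(1R,4S)-4-[(tert-butyldimethylsilyl)oxy]-1,2,2-trimethylcyclopentyl]pentane-1,3-dione
Conditions: NaH (2.5 equiv), ethyl propionate (3 equiv), THF, 60 °C; aq. NH4Cl
Reagents that add atoms: ethyl propionate, CCC(=O)OCC
Why: Crossed Claisen condensation: the methyl group is the only enolizable position of the hindered ketone, and formation of the stabilized diketonate should drive acylation by the ester.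

Step 13
Reactants: 16 (2E,4E,6E)-2,7-dimethylocta-2,4,6-trienedial
Product: 18 (2E,4E,6E,8E,10E)-4,9-dimethyldodeca-2,4,6,8,10-pentaenedial, via bis-dioxolane acetal of the pentaenedial 17 (not isolated)
Conditions: [(1,3-dioxolan-2-yl)methyl]PPh3Br (2.4 equiv), KOt-Bu, THF, 0 °C → rt; then 1 M HCl, THF, rt; dark
Reagents that add atoms: (1,3-dioxolan-2-ylmethyl)triphenylphosphonium bromide, C1COC(O1)C[P+](c2ccccc2)(c2ccccc2)c2ccccc2.[Br-]; water, O
Why: Double Wittig olefination with the acetal-masked two-carbon ylide (the masked product cannot be homologated further), then acid hydrolysis with Z-to-E equilibration of the new enal double bonds, should give the all-E C14 dialdehyde.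

Step 14
Reactants: 18 (2E,4E,6E,8E,10E)-4,9-dimethyldodeca-2,4,6,8,10-pentaenedial
Product: 19 (2E,4E,6E,8E,10E)-13,13-dibromo-4,9-dimethyltrideca-2,4,6,8,10,12-hexaenal
Conditions: Ph3PCHBr2 Br (1.0 equiv), KOt-Bu (1.0 equiv), THF, 0 °C; then 18 (2 equiv), −20 °C → rt; dark
Reagents that add atoms: (dibromomethyl)triphenylphosphonium bromide, BrC(Br)[P+](c1ccccc1)(c1ccccc1)c1ccccc1.[Br-]
Why: Ramirez (Corey–Fuchs-type) dibromoolefination with preformed Ph3P=CBr2: one equivalent of ylide against an excess of the symmetric dialdehyde should give the mono-olefin statistically, and unreacted 18 is recovered.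

Step 15
Reactants: 15 1-[(1R,4S)-4-[(tert-butyldimethylsilyl)oxy]-1,2,2-trimethylcyclopentyl]pentane-1,3-dione; 19 (2E,4E,6E,8E,10E)-13,13-dibromo-4,9-dimethyltrideca-2,4,6,8,10,12-hexaenal
Product: 22 (2Z,4E,6E,8E,10E,12E,14E)-17,17-dibromo-1-[(1R,4S)-4-[(tert-butyldimethylsilyl)oxy]-1,2,2-trimethylcyclopentyl]-3-hydroxy-4,8,13-trimethylheptadeca-2,4,6,8,10,12,14,16-octaen-1-one, via dibutoxyboron chelate of the diketone 20 (not isolated), via dibutoxyboron chelate of the condensation product 21 (not isolated)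
Conditions: 15, B2O3 (0.6 equiv), B(On-Bu)3 (2 equiv), EtOAc, 60 °C; then 19, n-BuNH2 (0.4 equiv), 60 °C; then 10% aq. AcOH, 40 °C; dark
Reagents that add atoms: none
Why: Pabon-type aldol condensation: boron chelation masks the central methylene and the enol, so the amine-catalysed condensation should take place at the ethyl CH2 (the only other enolizable site, the opposite flank being quaternary), and elimination gives the conjugated E trisubstituted C9'=C10' bond.

Step 16
Reactants: 22 (2Z,4E,6E,8E,10E,12E,14E)-17,17-dibromo-1-[(1R,4S)-4-[(tert-butyldimethylsilyl)oxy]-1,2,2-trimethylcyclopentyl]-3-hydroxy-4,8,13-trimethylheptadeca-2,4,6,8,10,12,14,16-octaen-1-one; 5 (1S,2S)-1,2-bis[(tert-butyldimethylsilyl)oxy]-4-ethynyl-3,5,5-trimethylcyclohex-3-ene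
Product: 27 (3S,4S,3'S,5'R)-3,4,3'-tris[(tert-butyldimethylsilyl)oxy]-8'-hydroxy-7,8-didehydro-β,κ-caroten-6'-one, via lithium acetylide of the alkyne 23 (not isolated), via alkynylzinc bromide 24 (not isolated), via lithium enolate of the dibromide 25 (not isolated), via lithium enolate of the bromoenyne 26 (not isolated)
Conditions: 5 (1.2 equiv), n-BuLi, THF, −78 °C, then ZnBr2, 0 °C; 22, LiHMDS (1.0 equiv), THF, −78 °C; mix, PdCl2(DPEphos) [DPEphos = bis(2-diphenylphosphinophenyl) ether] (5 mol %), 0 °C → rt; then Me2Zn (3 equiv), Pd[P(t-Bu)3]2 (5 mol %), rt; aq. NH4Cl; dark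
Reagents that add atoms: dimethylzinc, C[Zn]C
Why: Zerovalent palladium, formed from PdCl2(DPEphos) and the zinc reagent, should insert selectively into the C9–Br bond trans to the C10–C11 chain; transmetalation with alkynylzinc 24 and reductive elimination make the C8–C9 bond and give bromoenyne 26, after which the more active Pd[P(t-Bu)3]2 inserts into the remaining hindered C9–Br bond and couples it with Me2Zn with retention, so alkyne, methyl C19 and polyene are joined at C9 in one flask. The closest known reaction type is the tandem trans-selective alkynylation–methylation of 1,1-dibromo-1-alkenes by Negishi coupling, which gives (E)-3-methyl-3-en-1-ynes. No ring is closed and no stereocentre is formed; the stereo-element created is the C9=C10 geometry, fixed as E by the order of the two substitutions (alkynyl enters trans to C11, methyl takes the cis position with retention). The selectivities needed are mono- against double alkynylation and retention in the methylation: the first rests on the steric difference between the two C–Br bonds imposed by the C10–C11 substituent and on the wide-bite-angle DPEphos ligand, the second on the bulky trialkylphosphine, which should suppress isomerisation of the alkenylpalladium intermediate. The acidic chelated enol is masked beforehand as lithium enolate 25, which is inert to both organozinc reagents and returns as the enol on mild acidic work-up, while the silyl ethers and the polyene are not touched.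

Step 17
Reactants: 27 (3S,4S,3'S,5'R)-3,4,3'-tris[(tert-butyldimethylsilyl)oxy]-8'-hydroxy-7,8-didehydro-β,κ-caroten-6'-one
Product: 28 (3S,4S,3'S,5'R)-3,4,3',8'-tetrahydroxy-7,8-didehydro-β,κ-caroten-6'-one (CNP0114063.1)
Conditions: TBAF (6 equiv), AcOH (6 equiv), THF, rt, dark
Reagents that add atoms: none
Why: Fluoride-mediated cleavage of the three secondary silyl ethers, buffered with acetic acid so that the polyene enol-diketone is not exposed to strongly basic fluoride, should release the target without touching any stereocentre or double bond.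

## Compound list

1 | safranal (2,6,6-trimethylcyclohexa-1,3-diene-1-carbaldehyde) | CC1=C(C=O)C(C)(C)CC=C1 | starting material
2 | 1-ethynyl-2,6,6-trimethylcyclohexa-1,3-diene | CC1=C(C#C)C(C)(C)CC=C1 | intermediate
3 | (1R,6S)-3-ethynyl-2,4,4-trimethyl-7-oxabicyclo[4.1.0]hept-2-ene | CC1=C(C#C)C(C)(C)C[C@@H]2O[C@H]12 | intermediate
4 | (1S,2S)-4-ethynyl-3,5,5-trimethylcyclohex-3-ene-1,2-diol | CC1=C(C#C)C(C)(C)C[C@H](O)[C@H]1O | intermediate
5 | (1S,2S)-1,2-bis[(tert-butyldimethylsilyl)oxy]-4-ethynyl-3,5,5-trimethylcyclohex-3-ene | CC1=C(C#C)C(C)(C)C[C@H](O[Si](C)(C)C(C)(C)C)[C@H]1O[Si](C)(C)C(C)(C)C | intermediate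
6 | (4R,6R)-4-hydroxy-2,2,6-trimethylcyclohexan-1-one (actinol) | O=C1[C@H](C)C[C@@H](O)CC1(C)C | starting material
7 | (4R,6R)-4-[(tert-butyldimethylsilyl)oxy]-2,2,6-trimethylcyclohexan-1-one | O=C1[C@H](C)C[C@@H](O[Si](C)(C)C(C)(C)C)CC1(C)C | intermediate
8 | lithium (4R)-4-[(tert-butyldimethylsilyl)oxy]-2,6,6-trimethylcyclohex-1-en-1-olate | CC1=C([O-])C(C)(C)C[C@H](O[Si](C)(C)C(C)(C)C)C1.[Li+] | intermediate
9 | (4R)-4-[(tert-butyldimethylsilyl)oxy]-2,6,6-trimethylcyclohex-1-en-1-yl trifluoromethanesulfonate | CC1=C(OS(=O)(=O)C(F)(F)F)C(C)(C)C[C@H](O[Si](C)(C)C(C)(C)C)C1 | intermediate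
10 | [(4R)-4-[(tert-butyldimethylsilyl)oxy]-2,6,6-trimethylcyclohex-1-en-1-yl]methanol | CC1=C(CO)C(C)(C)C[C@H](O[Si](C)(C)C(C)(C)C)C1 | intermediate
11 | [(1R,4S,6R)-4-[(tert-butyldimethylsilyl)oxy]-2,2,6-trimethyl-7-oxabicyclo[4.1.0]heptan-1-yl]methanol | C[C@]12O[C@@]1(CO)C(C)(C)C[C@H](O[Si](C)(C)C(C)(C)C)C2 | intermediate
12 | [(1R,4S,6R)-4-[(tert-butyldimethylsilyl)oxy]-2,2,6-trimethyl-7-oxabicyclo[4.1.0]heptan-1-yl]methyl 4-methylbenzenesulfonate | C[C@]12O[C@@]1(COS(=O)(=O)c3ccc(C)cc3)C(C)(C)C[C@H](O[Si](C)(C)C(C)(C)C)C2 | intermediate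
13 | 2-[(1R,4S)-4-[(tert-butyldimethylsilyl)oxy]-1,2,2-trimethylcyclopentyl]-2-oxoethyl 4-methylbenzenesulfonate | Cc1ccc(cc1)S(=O)(=O)OCC(=O)[C@]2(C)C[C@@H](O[Si](C)(C)C(C)(C)C)CC2(C)C | intermediate
14 | 1-[(1R,4S)-4-[(tert-butyldimethylsilyl)oxy]-1,2,2-trimethylcyclopentyl]ethan-1-one | CC(=O)[C@]1(C)C[C@@H](O[Si](C)(C)C(C)(C)C)CC1(C)C | intermediate
15 | 1-[(1R,4S)-4-[(tert-butyldimethylsilyl)oxy]-1,2,2-trimethylcyclopentyl]pentane-1,3-dione | CCC(=O)CC(=O)[C@]1(C)C[C@@H](O[Si](C)(C)C(C)(C)C)CC1(C)C | intermediate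
16 | (2E,4E,6E)-2,7-dimethylocta-2,4,6-trienedial | O=C/C(C)=C/C=C/C=C(C)/C=O | starting material
17 | 2,2'-[(3E,5E,7E)-3,8-dimethyldeca-1,3,5,7,9-pentaene-1,10-diyl]bis(1,3-dioxolane), terminal double bonds as E/Z mixture | C1COC(O1)C=C/C(C)=C/C=C/C=C(C)/C=CC1OCCO1 | intermediate
18 | (2E,4E,6E,8E,10E)-4,9-dimethyldodeca-2,4,6,8,10-pentaenedial | O=C/C=C/C(C)=C/C=C/C=C(C)/C=C/C=O | intermediate
19 | (2E,4E,6E,8E,10E)-13,13-dibromo-4,9-dimethyltrideca-2,4,6,8,10,12-hexaenal | BrC(Br)=C/C=C/C(C)=C/C=C/C=C(C)/C=C/C=O | intermediate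
20 | dibutoxyboron chelate (2,2-dibutoxy-1,3,2-dioxaborinine form) of diketone 15 | CCCCO[B-]1(OCCCC)OC(CC)=CC(=[O+]1)[C@]2(C)C[C@@H](O[Si](C)(C)C(C)(C)C)CC2(C)C | intermediate
21 | dibutoxyboron chelate of enol-diketone 22 | BrC(Br)=C/C=C/C(C)=C/C=C/C=C(C)/C=C/C=C(C)/C1=CC(=[O+][B-](OCCCC)(OCCCC)O1)[C@]2(C)C[C@@H](O[Si](C)(C)C(C)(C)C)CC2(C)C | intermediate
22 | (2Z,4E,6E,8E,10E,12E,14E)-17,17-dibromo-1-[(1R,4S)-4-[(tert-butyldimethylsilyl)oxy]-1,2,2-trimethylcyclopentyl]-3-hydroxy-4,8,13-trimethylheptadeca-2,4,6,8,10,12,14,16-octaen-1-one | BrC(Br)=C/C=C/C(C)=C/C=C/C=C(C)/C=C/C=C(C)/C(O)=C/C(=O)[C@]1(C)C[C@@H](O[Si](C)(C)C(C)(C)C)CC1(C)C | intermediate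
23 | lithium acetylide of alkyne 5 | CC1=C(C#C[Li])C(C)(C)C[C@H](O[Si](C)(C)C(C)(C)C)[C@H]1O[Si](C)(C)C(C)(C)C | intermediate
24 | alkynylzinc bromide of alkyne 5 | CC1=C(C#C[Zn]Br)C(C)(C)C[C@H](O[Si](C)(C)C(C)(C)C)[C@H]1O[Si](C)(C)C(C)(C)C | intermediate
25 | lithium enolate of dibromide 22 | BrC(Br)=C/C=C/C(C)=C/C=C/C=C(C)/C=C/C=C(C)/C([O-])=C/C(=O)[C@]1(C)C[C@@H](O[Si](C)(C)C(C)(C)C)CC1(C)C.[Li+] | intermediate
26 | lithium enolate of the (9Z)-9-bromo-19-nor analogue of 27 (bromine on C9 cis to C11) | CC1=C(C#C/C(Br)=C/C=C/C(C)=C/C=C/C=C(C)/C=C/C=C(C)/C([O-])=C/C(=O)[C@]2(C)C[C@@H](O[Si](C)(C)C(C)(C)C)CC2(C)C)C(C)(C)C[C@H](O[Si](C)(C)C(C)(C)C)[C@H]1O[Si](C)(C)C(C)(C)C.[Li+] | intermediate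
27 | (3S,4S,3'S,5'R)-3,4,3'-tris[(tert-butyldimethylsilyl)oxy]-8'-hydroxy-7,8-didehydro-β,κ-caroten-6'-one | CC1=C(C#C/C(C)=C/C=C/C(C)=C/C=C/C=C(C)/C=C/C=C(C)/C(O)=C/C(=O)[C@]2(C)C[C@@H](O[Si](C)(C)C(C)(C)C)CC2(C)C)C(C)(C)C[C@H](O[Si](C)(C)C(C)(C)C)[C@H]1O[Si](C)(C)C(C)(C)C | intermediate
28 | (3S,4S,3'S,5'R)-3,4,3',8'-tetrahydroxy-7,8-didehydro-β,κ-caroten-6'-one (CNP0114063.1) | CC1=C(C#C/C(C)=C/C=C/C(C)=C/C=C/C=C(C)/C=C/C=C(C)/C(O)=C/C(=O)[C@]2(C)C[C@@H](O)CC2(C)C)C(C)(C)C[C@H](O)[C@H]1O | target

## Step count and risks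

Total step count: 17 (ring-A alkyne 4 steps, κ-ring diketone 8 steps, dibromo-hexaenal 2 steps, then 3 common steps).
Longest linear sequence: 11 steps (from 6 to 28: steps 5–12, then 15, 16 and 17).

Steps most likely to fail:

1. Step 16. The process at risk is substitution of the second C–Br bond by the alkynylzinc reagent (double alkynylation), stereochemical leakage at C9=C10 during the methylation, and slow transmetalation or decomposition caused by the metal diketonate on the long, light-sensitive polyenyl dibromide. The fallback sets out from alkyne 5 and dibromo aldehyde 19 and comes back at 27; it moves the union in front of the diketone and uses two separate couplings.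
   - Sonogashira coupling of 5 with 19 (PdCl2(dppf), CuI, i-Pr2NH, benzene, rt), which is also trans-selective, should give the isolable (2E,4E,6E,8E,10E,12Z)-13-bromo-15-[(3S,4S)-3,4-bis[(tert-butyldimethylsilyl)oxy]-2,6,6-trimethylcyclohex-1-en-1-yl]-4,9-dimethylpentadeca-2,4,6,8,10,12-hexaen-14-ynal F1.
   - Suzuki–Miyaura methylation with trimethylboroxine (Pd(PPh3)4, K2CO3, 1,4-dioxane, 80 °C) should give (2E,4E,6E,8E,10E,12E)-15-[(3S,4S)-3,4-bis[(tert-butyldimethylsilyl)oxy]-2,6,6-trimethylcyclohex-1-en-1-yl]-4,9,13-trimethylpentadeca-2,4,6,8,10,12-hexaen-14-ynal F2.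
   - Pabon condensation of F2 with diketone 15 (through chelate 20, under the conditions of step 15) should give the dibutoxyboron chelate of 27 F3, which is hydrolysed with aqueous acetic acid to 27.

2. Step 15. The process at risk is slow aldol condensation at the secondary (ethyl) carbon of the boron chelate, so that thermal E/Z isomerisation of the polyenal and amine-induced cleavage of the diketone compete. The fallback sets out from aldehyde 19 and methyl ketone 14 and comes back at 22; it forms the C7'–C8' bond instead of the C9'=C10' bond.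
   - Wittig olefination of 19 with ethyl 2-(triphenylphosphoranylidene)propanoate (toluene, 60 °C) should give ethyl (2E,4E,6E,8E,10E,12E)-15,15-dibromo-2,6,11-trimethylpentadeca-2,4,6,8,10,12,14-heptaenoate F4.
   - Ketone 14 is converted with LiHMDS (THF, −78 °C) into lithium 1-[(1R,4S)-4-[(tert-butyldimethylsilyl)oxy]-1,2,2-trimethylcyclopentyl]ethen-1-olate F5, and crossed Claisen condensation of two equivalents of F5 with F4 (−78 → 0 °C, then aq. NH4Cl) should give 22.

3. Step 10. The process at risk is capture of the tertiary cation by proton loss or by fluoride instead of ring-bond migration, slow ionization next to the electron-withdrawing sulfonate, and partial loss of the silyl ether under the Lewis acid. The fallback sets out from enol triflate 9 and comes back at 14; it uses the symmetric 1,2-dimethyl epoxide, for which ionization at either carbon leads to the same ketone and no deoxygenation is needed.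
   - Cuprate coupling of 9 (Me2CuLi, THF, −15 °C) should give tert-butyldimethyl{[(1R)-3,4,5,5-tetramethylcyclohex-3-en-1-yl]oxy}silane F6.
   - Epoxidation (mCPBA, NaHCO3, CH2Cl2, 0 °C) and chromatographic separation from the cis isomer should give tert-butyldimethyl{[(1S,4S,6R)-1,2,2,6-tetramethyl-7-oxabicyclo[4.1.0]heptan-4-yl]oxy}silane F7 (oxygen trans to the silyloxy group).
   - Semipinacol ring contraction of F7 (BF3·OEt2, CH2Cl2, −78 °C) should give 14 directly.

## Further compounds

F1 | step 16 | (2E,4E,6E,8E,10E,12Z)-13-bromo-15-[(3S,4S)-3,4-bis[(tert-butyldimethylsilyl)oxy]-2,6,6-trimethylcyclohex-1-en-1-yl]-4,9-dimethylpentadeca-2,4,6,8,10,12-hexaen-14-ynal | CC1=C(C#C/C(Br)=C/C=C/C(C)=C/C=C/C=C(C)/C=C/C=O)C(C)(C)C[C@H](O[Si](C)(C)C(C)(C)C)[C@H]1O[Si](C)(C)C(C)(C)C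
F2 | step 16 | (2E,4E,6E,8E,10E,12E)-15-[(3S,4S)-3,4-bis[(tert-butyldimethylsilyl)oxy]-2,6,6-trimethylcyclohex-1-en-1-yl]-4,9,13-trimethylpentadeca-2,4,6,8,10,12-hexaen-14-ynal | CC1=C(C#C/C(C)=C/C=C/C(C)=C/C=C/C=C(C)/C=C/C=O)C(C)(C)C[C@H](O[Si](C)(C)C(C)(C)C)[C@H]1O[Si](C)(C)C(C)(C)C
F3 | step 16 | dibutoxyboron chelate of 27 | CC1=C(C#C/C(C)=C/C=C/C(C)=C/C=C/C=C(C)/C=C/C=C(C)/C2=CC(=[O+][B-](OCCCC)(OCCCC)O2)[C@]3(C)C[C@@H](O[Si](C)(C)C(C)(C)C)CC3(C)C)C(C)(C)C[C@H](O[Si](C)(C)C(C)(C)C)[C@H]1O[Si](C)(C)C(C)(C)C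
F4 | step 15 | ethyl (2E,4E,6E,8E,10E,12E)-15,15-dibromo-2,6,11-trimethylpentadeca-2,4,6,8,10,12,14-heptaenoate | BrC(Br)=C/C=C/C(C)=C/C=C/C=C(C)/C=C/C=C(C)/C(=O)OCC
F5 | step 15 | lithium 1-[(1R,4S)-4-[(tert-butyldimethylsilyl)oxy]-1,2,2-trimethylcyclopentyl]ethen-1-olate | C=C([O-])[C@]1(C)C[C@@H](O[Si](C)(C)C(C)(C)C)CC1(C)C.[Li+]
F6 | step 10 | tert-butyldimethyl{[(1R)-3,4,5,5-tetramethylcyclohex-3-en-1-yl]oxy}silane | CC1=C(C)C(C)(C)C[C@H](O[Si](C)(C)C(C)(C)C)C1
F7 | step 10 | tert-butyldimethyl{[(1S,4S,6R)-1,2,2,6-tetramethyl-7-oxabicyclo[4.1.0]heptan-4-yl]oxy}silane | C[C@]12O[C@@]1(C)C(C)(C)C[C@H](O[Si](C)(C)C(C)(C)C)C2
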